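**Retrosynthetic overview**
1. The eleven-membered ring is closed last, at C8–C9, by an intramolecular Nozaki–Hiyama–Kishi reaction of a vinyl triflate with an aldehyde; this also creates the exocyclic methylene and the C9 carbinol (then acetylation, desilylation).
2. The open precursor comes from a B-alkyl Suzuki union (C1–C14) of a cis-hydrindenyl triflate with a C9–C14/C20 side chain made by copper-catalysed asymmetric allylic alkylation.
3. Key disconnection: the cis-fused six/five bicycle is cut back in one operation to an acyclic keto-aldehyde – aldol condensation (C15=C16, six-membered ring), then in the same flask an intramolecular ene reaction (C16–C7, five-membered ring).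
4. The keto-aldehyde comes from a catalyst-controlled syn-aldol (C2–C3) of 1-hydroxybutan-2-one with an α-quaternary aldehyde, itself made from geraniol by Sharpless epoxidation and epoxy silyl ether rearrangement (C4).
5. Ring order: six- and five-membered rings together, then the eleven-membered ring.

Assumption: the target carbons are labelled C1–C20 (C1=C15 ring alkene with methyl C17 on C15, C2/C3 diol carbons, C4 quaternary carbon with methyl C18, C7–C16 the CH–CH bond shared by the five- and eleven-membered rings, C8(=C19H2), C9 CH–OAc, C12 CH–C20H2OAc) and these labels are used for all intermediates; TBS = tert-butyldimethylsilyl, TES = triethylsilyl.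

**Step 1**
Reactants: 1 (E)-1,4-dibromobut-2-ene
Product: 2 (E)-4-bromobut-2-en-1-yl acetate
Conditions: KOAc (0.3 equiv relative to 1), 18-crown-6 (cat.), MeCN, 23 °C; excess 1 recovered
Reagents that add atoms: potassium acetate, CC(=O)[O-].[K+]
Why: Nucleophilic substitution (SN2) of one allylic bromide by acetate, with excess dibromide suppressing the diacetate; no stereocentre is formed.

**Step 2**
Reactants: 2 (E)-4-bromobut-2-en-1-yl acetate; 3 (3-bromopropoxy)(tert-butyl)dimethylsilane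
Product: 5 (2S)-5-[(tert-butyldimethylsilyl)oxy]-2-ethenylpentyl acetate, via Grignard reagent 4 (not isolated)
Conditions: 3, Mg, THF, 23 °C; then 2, CuBr·SMe2 (3 mol %), Taniaphos (3.3 mol %, enantiomer giving 2S), CH2Cl2, −78 °C
Reagents that add atoms: none
Why: Copper-catalysed asymmetric allylic alkylation (SN2′) gives the branched product, the chiral ferrocenyl diphosphine setting C12, and at −78 °C the acetate is not attacked.

**Step 3**
Reactants: 6 geraniol
Product: 7 (2S,3S)-2,3-epoxygeraniol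
Conditions: L-(+)-diethyl tartrate (12 mol %), Ti(OiPr)4 (10 mol %), t-BuOOH, 4 Å molecular sieves, CH2Cl2, −20 °C
Reagents that add atoms: tert-butyl hydroperoxide, CC(C)(C)OO
Why: Sharpless asymmetric epoxidation; the L-tartrate complex gives the (2S,3S) epoxide, whose tertiary carbon becomes C4.

**Step 4**
Reactants: 7 (2S,3S)-2,3-epoxygeraniol
Product: 8 triethyl{[(2S,3S)-3-methyl-3-(4-methylpent-3-en-1-yl)oxiran-2-yl]methoxy}silane
Conditions: TESCl, imidazole, CH2Cl2, 0 °C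
Reagents that add atoms: chlorotriethylsilane, CC[Si](Cl)(CC)CC
Why: Silylation of the primary alcohol prepares the epoxy silyl ether needed for the rearrangement; stereocentres untouched.

**Step 5**
Reactants: 8 triethyl{[(2S,3S)-3-methyl-3-(4-methylpent-3-en-1-yl)oxiran-2-yl]methoxy}silane
Product: 9 (2S)-2,6-dimethyl-2-{[(triethylsilyl)oxy]methyl}hept-5-enal
Conditions: MeAl(OAr)2 (Ar = 4-bromo-2,6-di-tert-butylphenyl, 20 mol %), CH2Cl2, −78 → −20 °C
Reagents that add atoms: none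
Why: Yamamoto–Maruoka epoxy silyl ether rearrangement (semipinacol type): the epoxide opens at the tertiary carbon and the silyloxymethyl group migrates anti to the leaving oxygen, transferring the epoxide chirality to quaternary C4.

**Step 6**
Reactants: 9 (2S)-2,6-dimethyl-2-{[(triethylsilyl)oxy]methyl}hept-5-enal; 10 1-hydroxybutan-2-one
Product: 11 (4S,5R,6S)-4,5-dihydroxy-6,10-dimethyl-6-{[(triethylsilyl)oxy]methyl}undec-9-en-3-one
Conditions: 10 (5 equiv), O-tert-butyl-D-threonine (20 mol %), N-methylpyrrolidone, 4 °C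
Reagents that add atoms: none
Why: Primary-amine-catalysed direct syn-aldol of a hydroxyketone (Barbas type); the enamine of 10 adds to one aldehyde face under catalyst control, setting C2 and C3 as the syn diol that becomes the trans ring diol.

**Step 7**
Reactants: 11 (4S,5R,6S)-4,5-dihydroxy-6,10-dimethyl-6-{[(triethylsilyl)oxy]methyl}undec-9-en-3-one
Product: 12 (4S,5R,6S)-4,5-bis[(tert-butyldimethylsilyl)oxy]-6,10-dimethyl-6-{[(triethylsilyl)oxy]methyl}undec-9-en-3-one
Conditions: TBSOTf (2.5 equiv), 2,6-lutidine, CH2Cl2, −78 → 0 °C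
Reagents that add atoms: tert-butyldimethylsilyl trifluoromethanesulfonate, CC(C)(C)[Si](C)(C)OS(=O)(=O)C(F)(F)F
Why: Silyl ether formation on both secondary alcohols with a protecting group that tolerates the Lewis acid, bases and palladium used later; the TES ether survives.

**Step 8**
Reactants: 12 (4S,5R,6S)-4,5-bis[(tert-butyldimethylsilyl)oxy]-6,10-dimethyl-6-{[(triethylsilyl)oxy]methyl}undec-9-en-3-one
Product: 13 (2R)-2-{(1R,2S)-1,2-bis[(tert-butyldimethylsilyl)oxy]-3-oxopentyl}-2,6-dimethylhept-5-enal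
Conditions: (COCl)2, DMSO, CH2Cl2, −78 → −30 °C; then Et3N
Reagents that add atoms: none
Why: Swern conditions cleave and oxidise a primary TES ether directly to the aldehyde while secondary TBS ethers remain; the new aldehyde is non-enolisable, so C4 is safe.

**Step 9**
Reactants: 13 (2R)-2-{(1R,2S)-1,2-bis[(tert-butyldimethylsilyl)oxy]-3-oxopentyl}-2,6-dimethylhept-5-enal
Product: 15 (3R,3aS,4S,6S,7R,7aS)-6,7-bis[(tert-butyldimethylsilyl)oxy]-4,7a-dimethyl-3-(prop-1-en-2-yl)octahydro-5H-inden-5-one, via cyclohexenone 14 (not isolated)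
Conditions: piperidine, AcOH (20 mol % each), 4 Å molecular sieves, PhMe, 60 °C; then Me2AlCl (3 equiv), CH2Cl2, −78 → 0 °C, same flask
Reagents that add atoms: none
Why: Proposed new method: amine-catalysed intramolecular aldol condensation of the ethyl ketone onto the non-enolisable aldehyde closes cyclohexenone 14 (C15=C16), and Me2AlCl then activates this enone for an intramolecular ene reaction with the prenyl terminus, in which C16–C7 bond formation and transfer of a C19 methyl hydrogen to C15 through one cyclic transition state force attack from the face carrying the C5 tether (cis ring fusion at C16) and place C8 cis to C15 (C7), the C2 centre being held trans to C3 thermodynamically; the closest known reactions are the domino Knoevenagel–ene sequence and Lewis-acid-promoted ene cyclisations of enones onto 1,6-related alkenes.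

**Step 10**
Reactants: 15 (3R,3aS,4S,6S,7R,7aS)-6,7-bis[(tert-butyldimethylsilyl)oxy]-4,7a-dimethyl-3-(prop-1-en-2-yl)octahydro-5H-inden-5-one
Product: 16 (3R,3aR,6S,7R,7aS)-6,7-bis[(tert-butyldimethylsilyl)oxy]-4,7a-dimethyl-3-(prop-1-en-2-yl)-2,3,3a,6,7,7a-hexahydro-1H-inden-5-yl trifluoromethanesulfonate
Conditions: KN(SiMe3)2, THF, −78 °C; then PhNTf2, −78 → 0 °C
Reagents that add atoms: N-phenylbis(trifluoromethanesulfonimide), O=S(=O)(N(c1ccccc1)S(=O)(=O)C(F)(F)F)C(F)(F)F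
Why: Enol triflate formation; enolisation occurs away from the silyloxy-bearing C2 (the usual α′ preference of α-oxygenated ketones), fixing the C1=C15 alkene and erasing the C15 centre.

**Step 11**
Reactants: 16 (3R,3aR,6S,7R,7aS)-6,7-bis[(tert-butyldimethylsilyl)oxy]-4,7a-dimethyl-3-(prop-1-en-2-yl)-2,3,3a,6,7,7a-hexahydro-1H-inden-5-yl trifluoromethanesulfonate; 5 (2S)-5-[(tert-butyldimethylsilyl)oxy]-2-ethenylpentyl acetate
Product: 18 (2R)-2-(2-{(3R,3aS,6R,7R,7aS)-6,7-bis[(tert-butyldimethylsilyl)oxy]-4,7a-dimethyl-3-(prop-1-en-2-yl)-2,3,3a,6,7,7a-hexahydro-1H-inden-5-yl}ethyl)-5-[(tert-butyldimethylsilyl)oxy]pentyl acetate, via alkylborane 17 (not isolated)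
Conditions: 5 (1.5 equiv), 9-BBN-H, THF, 23 °C; then 16, PdCl2(dppf) (10 mol %), AsPh3, Cs2CO3, DMF–H2O, 23 → 40 °C
Reagents that add atoms: none
Why: Hydroboration of the vinyl group followed by B-alkyl Suzuki–Miyaura coupling with the enol triflate forms C1–C14; acetate, silyl ethers and the isopropenyl group are tolerated and no stereocentre changes.

**Step 12**
Reactants: 18 (2R)-2-(2-{(3R,3aS,6R,7R,7aS)-6,7-bis[(tert-butyldimethylsilyl)oxy]-4,7a-dimethyl-3-(prop-1-en-2-yl)-2,3,3a,6,7,7a-hexahydro-1H-inden-5-yl}ethyl)-5-[(tert-butyldimethylsilyl)oxy]pentyl acetate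
Product: 20 (2R)-2-(2-{(3R,3aS,6R,7R,7aS)-3-acetyl-6,7-bis[(tert-butyldimethylsilyl)oxy]-4,7a-dimethyl-2,3,3a,6,7,7a-hexahydro-1H-inden-5-yl}ethyl)-5-[(tert-butyldimethylsilyl)oxy]pentyl acetate, via diol 19 (not isolated)
Conditions: OsO4 (2 mol %), NaIO4 (4 equiv), 2,6-lutidine, dioxane–H2O (3:1), 23 °C
Reagents that add atoms: sodium periodate (terminal oxidant, oxygen delivered through OsO4), [Na+].[O-]I(=O)(=O)=O; water, O
Why: Lemieux–Johnson oxidative cleavage; OsO4 reacts with the unhindered 1,1-disubstituted alkene far faster than with the shielded tetrasubstituted C1=C15 alkene, and the lutidine buffer avoids epimerisation at C7.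

**Step 13**
Reactants: 20 (2R)-2-(2-{(3R,3aS,6R,7R,7aS)-3-acetyl-6,7-bis[(tert-butyldimethylsilyl)oxy]-4,7a-dimethyl-2,3,3a,6,7,7a-hexahydro-1H-inden-5-yl}ethyl)-5-[(tert-butyldimethylsilyl)oxy]pentyl acetate
Product: 21 (2R)-2-(2-{(3R,3aS,6R,7R,7aS)-6,7-bis[(tert-butyldimethylsilyl)oxy]-4,7a-dimethyl-3-[1-(trifluoromethanesulfonyloxy)ethenyl]-2,3,3a,6,7,7a-hexahydro-1H-inden-5-yl}ethyl)-5-[(tert-butyldimethylsilyl)oxy]pentyl acetate
Conditions: LiN(SiMe3)2 (1.1 equiv), THF, −78 °C; then PhNTf2, −78 → 0 °C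
Reagents that add atoms: N-phenylbis(trifluoromethanesulfonimide), O=S(=O)(N(c1ccccc1)S(=O)(=O)C(F)(F)F)C(F)(F)F
Why: Kinetic enolisation of the methyl ketone at the methyl group and O-triflation give the 1,1-disubstituted vinyl triflate; the more acidic ketone reacts before the acetate and C7 is not deprotonated.

**Step 14**
Reactants: 21 (2R)-2-(2-{(3R,3aS,6R,7R,7aS)-6,7-bis[(tert-butyldimethylsilyl)oxy]-4,7a-dimethyl-3-[1-(trifluoromethanesulfonyloxy)ethenyl]-2,3,3a,6,7,7a-hexahydro-1H-inden-5-yl}ethyl)-5-[(tert-butyldimethylsilyl)oxy]pentyl acetate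
Product: 22 (2R)-2-(2-{(3R,3aS,6R,7R,7aS)-6,7-bis[(tert-butyldimethylsilyl)oxy]-4,7a-dimethyl-3-[1-(trifluoromethanesulfonyloxy)ethenyl]-2,3,3a,6,7,7a-hexahydro-1H-inden-5-yl}ethyl)-5-hydroxypentyl acetate
Conditions: HF·pyridine, pyridine, THF, 0 °C
Reagents that add atoms: none
Why: Selective silyl ether cleavage; the unhindered primary TBS ether is removed while the two hindered secondary TBS ethers, the vinyl triflate and the acetate survive.

**Step 15**
Reactants: 22 (2R)-2-(2-{(3R,3aS,6R,7R,7aS)-6,7-bis[(tert-butyldimethylsilyl)oxy]-4,7a-dimethyl-3-[1-(trifluoromethanesulfonyloxy)ethenyl]-2,3,3a,6,7,7a-hexahydro-1H-inden-5-yl}ethyl)-5-hydroxypentyl acetate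
Product: 23 (2R)-2-(2-{(3R,3aS,6R,7R,7aS)-6,7-bis[(tert-butyldimethylsilyl)oxy]-4,7a-dimethyl-3-[1-(trifluoromethanesulfonyloxy)ethenyl]-2,3,3a,6,7,7a-hexahydro-1H-inden-5-yl}ethyl)-5-oxopentyl acetate
Conditions: Dess–Martin periodinane, NaHCO3, CH2Cl2, 23 °C
Reagents that add atoms: none
Why: Dess–Martin oxidation of the primary alcohol to the C9 aldehyde under buffered, neutral conditions that leave all other groups intact.

**Step 16**
Reactants: 23 (2R)-2-(2-{(3R,3aS,6R,7R,7aS)-6,7-bis[(tert-butyldimethylsilyl)oxy]-4,7a-dimethyl-3-[1-(trifluoromethanesulfonyloxy)ethenyl]-2,3,3a,6,7,7a-hexahydro-1H-inden-5-yl}ethyl)-5-oxopentyl acetate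
Product: 24 tricyclic allylic alcohol (2R,3R,4S,7R,9S,12R,16S): the target skeleton carrying 2-OTBS, 3-OTBS, free 9-OH and 20-OAc
Conditions: CrCl2 (6 equiv), NiCl2 (1 mol %), DMSO, 23 °C, 2 mM, slow addition of 23
Reagents that add atoms: none
Why: Intramolecular Nozaki–Hiyama–Kishi reaction closes the eleven-membered ring at C8–C9 and gives the exocyclic methylene and C9 carbinol in one step; addition through the conformer with the carbonyl oxygen on the outside of the forming ring is expected to give the 9S alcohol (substrate control).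

**Step 17**
Reactants: 24 tricyclic allylic alcohol (2R,3R,4S,7R,9S,12R,16S)
Product: 25 9,20-diacetate 2,3-bis(TBS ether) of the target (2R,3R,4S,7R,9S,12R,16S)
Conditions: Ac2O, DMAP, pyridine, 23 °C
Reagents that add atoms: acetic anhydride, CC(=O)OC(C)=O
Why: Acylation of the only free hydroxyl (C9) with retention of configuration.

**Step 18**
Reactants: 25 9,20-diacetate 2,3-bis(TBS ether) of the target
Product: 26 target CNP0193272.1 (2R,3R,4S,7R,9S,12R,16S)
Conditions: HF·pyridine, THF, 0 → 23 °C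
Reagents that add atoms: none
Why: Fluoride-mediated silyl ether cleavage frees the trans-2,3-diol under mildly acidic conditions that do not cleave or migrate the acetates.

**Compound list**
1 | (E)-1,4-dibromobut-2-ene | BrC/C=C/CBr | starting material
2 | (E)-4-bromobut-2-en-1-yl acetate | CC(=O)OC/C=C/CBr | intermediate
3 | (3-bromopropoxy)(tert-butyl)dimethylsilane | CC(C)(C)[Si](C)(C)OCCCBr | starting material
4 | {3-[(tert-butyldimethylsilyl)oxy]propyl}magnesium bromide | CC(C)(C)[Si](C)(C)OCCC[Mg]Br | intermediate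
5 | (2S)-5-[(tert-butyldimethylsilyl)oxy]-2-ethenylpentyl acetate | CC(C)(C)[Si](C)(C)OCCC[C@H](COC(C)=O)C=C | intermediate
6 | geraniol, (2E)-3,7-dimethylocta-2,6-dien-1-ol | CC(C)=CCC/C(C)=C/CO | starting material
7 | (2S,3S)-2,3-epoxygeraniol, [(2S,3S)-3-methyl-3-(4-methylpent-3-en-1-yl)oxiran-2-yl]methanol | CC(C)=CCC[C@]1(C)O[C@H]1CO | intermediate
8 | triethyl{[(2S,3S)-3-methyl-3-(4-methylpent-3-en-1-yl)oxiran-2-yl]methoxy}silane | CC(C)=CCC[C@]1(C)O[C@H]1CO[Si](CC)(CC)CC | intermediate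
9 | (2S)-2,6-dimethyl-2-{[(triethylsilyl)oxy]methyl}hept-5-enal | CC(C)=CCC[C@](CO[Si](CC)(CC)CC)(C)C=O | intermediate
10 | 1-hydroxybutan-2-one | CCC(=O)CO | starting material
11 | (4S,5R,6S)-4,5-dihydroxy-6,10-dimethyl-6-{[(triethylsilyl)oxy]methyl}undec-9-en-3-one | CC(C)=CCC[C@](CO[Si](CC)(CC)CC)(C)[C@@H](O)[C@H](O)C(=O)CC | intermediate
12 | (4S,5R,6S)-4,5-bis[(tert-butyldimethylsilyl)oxy]-6,10-dimethyl-6-{[(triethylsilyl)oxy]methyl}undec-9-en-3-one | CC(C)=CCC[C@](CO[Si](CC)(CC)CC)(C)[C@@H](O[Si](C)(C)C(C)(C)C)[C@H](O[Si](C)(C)C(C)(C)C)C(=O)CC | intermediate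
13 | (2R)-2-{(1R,2S)-1,2-bis[(tert-butyldimethylsilyl)oxy]-3-oxopentyl}-2,6-dimethylhept-5-enal | CC(C)=CCC[C@](C=O)(C)[C@@H](O[Si](C)(C)C(C)(C)C)[C@H](O[Si](C)(C)C(C)(C)C)C(=O)CC | intermediate
14 | (4S,5R,6S)-5,6-bis[(tert-butyldimethylsilyl)oxy]-2,4-dimethyl-4-(4-methylpent-3-en-1-yl)cyclohex-2-en-1-one | CC(C)=CCC[C@]1(C)[C@@H](O[Si](C)(C)C(C)(C)C)[C@H](O[Si](C)(C)C(C)(C)C)C(=O)C(C)=C1 | intermediate
15 | (3R,3aS,4S,6S,7R,7aS)-6,7-bis[(tert-butyldimethylsilyl)oxy]-4,7a-dimethyl-3-(prop-1-en-2-yl)octahydro-5H-inden-5-one (cis-fused) | O=C1[C@@H](C)[C@@H]2[C@H](C(C)=C)CC[C@]2(C)[C@@H](O[Si](C)(C)C(C)(C)C)[C@@H]1O[Si](C)(C)C(C)(C)C | intermediate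
16 | (3R,3aR,6S,7R,7aS)-6,7-bis[(tert-butyldimethylsilyl)oxy]-4,7a-dimethyl-3-(prop-1-en-2-yl)-2,3,3a,6,7,7a-hexahydro-1H-inden-5-yl trifluoromethanesulfonate | FC(F)(F)S(=O)(=O)OC1=C(C)[C@@H]2[C@H](C(C)=C)CC[C@]2(C)[C@@H](O[Si](C)(C)C(C)(C)C)[C@@H]1O[Si](C)(C)C(C)(C)C | intermediate
17 | (2R)-2-[2-(9-borabicyclo[3.3.1]nonan-9-yl)ethyl]-5-[(tert-butyldimethylsilyl)oxy]pentyl acetate | CC(C)(C)[Si](C)(C)OCCC[C@H](COC(C)=O)CCB1C2CCCC1CCC2 | intermediate
18 | (2R)-2-(2-{(3R,3aS,6R,7R,7aS)-6,7-bis[(tert-butyldimethylsilyl)oxy]-4,7a-dimethyl-3-(prop-1-en-2-yl)-2,3,3a,6,7,7a-hexahydro-1H-inden-5-yl}ethyl)-5-[(tert-butyldimethylsilyl)oxy]pentyl acetate | CC(C)(C)[Si](C)(C)OCCC[C@H](COC(C)=O)CCC1=C(C)[C@@H]2[C@H](C(C)=C)CC[C@]2(C)[C@@H](O[Si](C)(C)C(C)(C)C)[C@@H]1O[Si](C)(C)C(C)(C)C | intermediate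
19 | diol from 18: the prop-1-en-2-yl group converted into 1,2-dihydroxypropan-2-yl (both epimers at the new carbinol carbon) | CC(C)(C)[Si](C)(C)OCCC[C@H](COC(C)=O)CCC1=C(C)[C@@H]2[C@H](C(C)(O)CO)CC[C@]2(C)[C@@H](O[Si](C)(C)C(C)(C)C)[C@@H]1O[Si](C)(C)C(C)(C)C | intermediate
20 | (2R)-2-(2-{(3R,3aS,6R,7R,7aS)-3-acetyl-6,7-bis[(tert-butyldimethylsilyl)oxy]-4,7a-dimethyl-2,3,3a,6,7,7a-hexahydro-1H-inden-5-yl}ethyl)-5-[(tert-butyldimethylsilyl)oxy]pentyl acetate | CC(C)(C)[Si](C)(C)OCCC[C@H](COC(C)=O)CCC1=C(C)[C@@H]2[C@H](C(C)=O)CC[C@]2(C)[C@@H](O[Si](C)(C)C(C)(C)C)[C@@H]1O[Si](C)(C)C(C)(C)C | intermediate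
21 | (2R)-2-(2-{(3R,3aS,6R,7R,7aS)-6,7-bis[(tert-butyldimethylsilyl)oxy]-4,7a-dimethyl-3-[1-(trifluoromethanesulfonyloxy)ethenyl]-2,3,3a,6,7,7a-hexahydro-1H-inden-5-yl}ethyl)-5-[(tert-butyldimethylsilyl)oxy]pentyl acetate | CC(C)(C)[Si](C)(C)OCCC[C@H](COC(C)=O)CCC1=C(C)[C@@H]2[C@H](C(=C)OS(=O)(=O)C(F)(F)F)CC[C@]2(C)[C@@H](O[Si](C)(C)C(C)(C)C)[C@@H]1O[Si](C)(C)C(C)(C)C | intermediate
22 | (2R)-2-(2-{(3R,3aS,6R,7R,7aS)-6,7-bis[(tert-butyldimethylsilyl)oxy]-4,7a-dimethyl-3-[1-(trifluoromethanesulfonyloxy)ethenyl]-2,3,3a,6,7,7a-hexahydro-1H-inden-5-yl}ethyl)-5-hydroxypentyl acetate | OCCC[C@H](COC(C)=O)CCC1=C(C)[C@@H]2[C@H](C(=C)OS(=O)(=O)C(F)(F)F)CC[C@]2(C)[C@@H](O[Si](C)(C)C(C)(C)C)[C@@H]1O[Si](C)(C)C(C)(C)C | intermediate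
23 | (2R)-2-(2-{(3R,3aS,6R,7R,7aS)-6,7-bis[(tert-butyldimethylsilyl)oxy]-4,7a-dimethyl-3-[1-(trifluoromethanesulfonyloxy)ethenyl]-2,3,3a,6,7,7a-hexahydro-1H-inden-5-yl}ethyl)-5-oxopentyl acetate | O=CCC[C@H](COC(C)=O)CCC1=C(C)[C@@H]2[C@H](C(=C)OS(=O)(=O)C(F)(F)F)CC[C@]2(C)[C@@H](O[Si](C)(C)C(C)(C)C)[C@@H]1O[Si](C)(C)C(C)(C)C | intermediate
24 | tricyclic allylic alcohol (2R,3R,4S,7R,9S,12R,16S): target skeleton with 2-OTBS, 3-OTBS, 9-OH, 20-OAc | C=C1[C@@H](O)CC[C@H](COC(C)=O)CCC2=C(C)[C@@H]3[C@H]1CC[C@]3(C)[C@@H](O[Si](C)(C)C(C)(C)C)[C@@H]2O[Si](C)(C)C(C)(C)C | intermediate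
25 | 9,20-diacetate 2,3-bis(TBS ether) of the target (2R,3R,4S,7R,9S,12R,16S) | C=C1[C@@H](OC(C)=O)CC[C@H](COC(C)=O)CCC2=C(C)[C@@H]3[C@H]1CC[C@]3(C)[C@@H](O[Si](C)(C)C(C)(C)C)[C@@H]2O[Si](C)(C)C(C)(C)C | intermediate
26 | CNP0193272.1 (2R,3R,4S,7R,9S,12R,16S): 9,20-diacetoxy-2,3-dihydroxy tricycle | C=C1[C@@H](OC(C)=O)CC[C@H](COC(C)=O)CCC2=C(C)[C@@H]3[C@H]1CC[C@]3(C)[C@@H](O)[C@@H]2O | target

**Totals**
Total step count: 18. Longest linear sequence: 16 steps (geraniol 6 → 26, steps 3–18); the side chain 5 takes 2 steps and joins at step 11.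

**Three steps most likely to fail, each with one fallback**

Step 9 (one-flask aldol condensation/ene bicyclisation). The ene stage may be slow at the hindered enone or may give chloride-trapped or proton-loss isomers. The fallback sets out from 13 and comes back at 15. Only the amine-catalysed condensation is run and cyclohexenone 14 is isolated. Irradiation of 14 (350 nm, CH2Cl2, −40 °C) gives, by intramolecular enone–alkene [2+2] photocycloaddition, the cis-fused cyclobutane photoadduct F4 (bonds C16–C7 and C15–C8). Further irradiation at 300 nm causes Norrish type-2 abstraction of a hydrogen from a C8 methyl by the excited C1 ketone and cleavage of the C15–C8 bond. The enol formed tautomerises to the same ketone 15, with the C16/C7 cis relationship fixed by the cyclobutane.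

Step 6 (organocatalytic syn-aldol onto an α-quaternary aldehyde). The neopentyl aldehyde may react too slowly or with poor diastereocontrol. The fallback sets out from 9 and comes back at 11. An Evans boron aldol of (4S)-4-benzyl-3-{[(4-methoxybenzyl)oxy]acetyl}-1,3-oxazolidin-2-one (Bu2BOTf, Et3N, CH2Cl2, −78 °C) with 9 gives the syn-glycolate adduct F1 under auxiliary control. AlMe3/MeONHMe·HCl converts F1 into the Weinreb amide F2, and EtMgBr then gives the PMB-protected ethyl ketone F3. DDQ (CH2Cl2–pH 7 buffer) removes the 4-methoxybenzyl group to give diol 11.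

Step 16 (eleven-membered Nozaki–Hiyama–Kishi closure). Apart from moderate yield, the C9 configuration is only substrate-controlled and may come out mixed or inverted. The fallback sets out from the crude step-16 product, that is 24 together with its C9 epimer, the 9R alcohol F5, and comes back at 24. The mixture is oxidised (MnO2, CH2Cl2) to the single α-methylene ketone F6. Corey–Bakshi–Shibata reduction (oxazaborolidine enantiomer chosen for the 9S carbinol, BH3·SMe2, THF, −40 °C) then sets C9 under reagent control and returns 24.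

**Further compounds**
F1 | step 6 | (4S)-4-benzyl-3-[(2S,3R,4S)-3-hydroxy-2-[(4-methoxybenzyl)oxy]-4,8-dimethyl-4-{[(triethylsilyl)oxy]methyl}non-7-enoyl]-1,3-oxazolidin-2-one | CC(C)=CCC[C@](CO[Si](CC)(CC)CC)(C)[C@@H](O)[C@H](OCc1ccc(OC)cc1)C(=O)N2C(=O)OC[C@@H]2Cc3ccccc3
F2 | step 6 | (2S,3R,4S)-3-hydroxy-N-methoxy-2-[(4-methoxybenzyl)oxy]-N,4,8-trimethyl-4-{[(triethylsilyl)oxy]methyl}non-7-enamide | CC(C)=CCC[C@](CO[Si](CC)(CC)CC)(C)[C@@H](O)[C@H](OCc1ccc(OC)cc1)C(=O)N(C)OC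
F3 | step 6 | (4S,5R,6S)-5-hydroxy-4-[(4-methoxybenzyl)oxy]-6,10-dimethyl-6-{[(triethylsilyl)oxy]methyl}undec-9-en-3-one | CC(C)=CCC[C@](CO[Si](CC)(CC)CC)(C)[C@@H](O)[C@H](OCc1ccc(OC)cc1)C(=O)CC
F4 | step 9 | cyclobutane photoadduct of 14 (new bonds C16–C7 and C15–C8, gem-dimethyl on C8, cis-fused to both rings) | O=C1[C@@]3(C)[C@@H]2[C@H](C3(C)C)CC[C@]2(C)[C@@H](O[Si](C)(C)C(C)(C)C)[C@@H]1O[Si](C)(C)C(C)(C)C
F5 | step 16 | 9R epimer of 24 | C=C1[C@H](O)CC[C@H](COC(C)=O)CCC2=C(C)[C@@H]3[C@H]1CC[C@]3(C)[C@@H](O[Si](C)(C)C(C)(C)C)[C@@H]2O[Si](C)(C)C(C)(C)C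
F6 | step 16 | 9-oxo compound (α-methylene ketone) derived from 24 and F5 | C=C1C(=O)CC[C@H](COC(C)=O)CCC2=C(C)[C@@H]3[C@H]1CC[C@]3(C)[C@@H](O[Si](C)(C)C(C)(C)C)[C@@H]2O[Si](C)(C)C(C)(C)C
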